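**Retrosynthetic overview**
1. The dihydrobenzofuran ring is closed last: after global debenzylation, the free 7-OH adds to the p-quinone methide formed from the C-β carbinol.
2. The key late coupling joins two C15 halves. The C-8 carbon of a (2S)-tribenzyl flavan opens a racemic aurone epoxide at its acetal-type C-2, forming the spiro quaternary centre and the C8–C2 bond.
3. The flavan pyran ring is formed by asymmetric transfer hydrogenation (ATH) of a dihydrochalcone followed by Mitsunobu closure (inversion). The benzofuranone ring is formed by intramolecular O-alkylation, and the aurone by aldol condensation.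
4. Both phloroglucinol-type rings come from resorcinol by Ir-catalysed C–H borylation and oxidation. The 4-hydroxyphenyl units come from 4-bromophenol.

**Assumptions**
- Both rings of the spiro core carry only benzyl protection until the end, so no O-5/O-7 differentiation is needed.
- C-8 of 5,7-bis(benzyloxy)flavans is the more reactive and less hindered site, by analogy with regioselective 8-bromination of benzylated flavans.
- The natural spiro epimer is identified by comparing the final product with reported data.

---

**Step 1**
Reactants: 1, resorcinol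
Product: 2, 1,3-bis(benzyloxy)benzene
Conditions: BnBr (2.2 equiv), K2CO3, acetone, reflux
Reagents that add atoms: benzyl bromide, BrCc1ccccc1
Why: Double Williamson O-alkylation gives benzyl ethers that survive every later step and are removed by hydrogenolysis at the end.

**Step 2**
Reactants: 2
Product: 3, 2-[3,5-bis(benzyloxy)phenyl]-4,4,5,5-tetramethyl-1,3,2-dioxaborolane
Conditions: [Ir(OMe)(cod)]2 (1.5 mol%), dtbpy (3 mol%), B2pin2, THF, 80 °C
Reagents that add atoms: bis(pinacolato)diboron, CC1(C)OB(OC1(C)C)B1OC(C)(C)C(C)(C)O1
Why: Sterically controlled Ir-catalysed C–H borylation of a 1,3-disubstituted arene occurs only at C-5, meta to both OBn groups, which sets the 1,3,5-trioxygenated pattern.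

**Step 3**
Reactants: 3
Product: 4, 3,5-bis(benzyloxy)phenol
Conditions: 30% aq. H2O2, NaOH, THF, 0 °C → rt
Reagents that add atoms: hydrogen peroxide, OO
Why: Oxidative deborylation converts C–B to C–OH with retention, giving the bis-benzylated phloroglucinol.

**Step 4**
Reactants: 5, 4-bromophenol
Product: 6, 1-(benzyloxy)-4-bromobenzene
Conditions: BnBr, K2CO3, acetone, reflux
Reagents that add atoms: benzyl bromide, BrCc1ccccc1
Why: O-Benzylation masks the phenol that becomes the B-ring 4-OH (flavan 4′-OH and the C-β aryl 4-OH).

**Step 5**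
Reactants: 6
Product: 7, 4-(benzyloxy)benzaldehyde
Conditions: n-BuLi, THF, –78 °C; then DMF
Reagents that add atoms: N,N-dimethylformamide, CN(C)C=O
Why: Li–Br exchange followed by formylation installs the aldehyde at the position of the bromide (Bouveault formylation).

**Step 6**
Reactants: 6; 8, N-methoxy-N-methylacetamide
Product: 9, 1-[4-(benzyloxy)phenyl]ethan-1-one
Conditions: Mg, THF (ArMgBr), then 8, 0 °C → rt
Reagents that add atoms: none
Why: The Weinreb amide stops at the ketone stage through a stable chelated intermediate, so no tertiary alcohol forms.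

**Step 7**
Reactants: 4
Product: 10, 2-hydroxy-4,6-bis(benzyloxy)benzaldehyde
Conditions: MgCl2, Et3N, (CH2O)n, MeCN, reflux
Reagents that add atoms: paraformaldehyde (formaldehyde), C=O
Why: Mg-phenoxide-directed ortho-formylation (Casnati–Skattebøl) occurs at the equivalent positions ortho to OH, not at the para position flanked by two OBn groups.

**Step 8**
Reactants: 10; 9
Product: 11, (E)-3-[4,6-bis(benzyloxy)-2-hydroxyphenyl]-1-[4-(benzyloxy)phenyl]prop-2-en-1-one
Conditions: KOH, EtOH/H2O, rt → 40 °C
Reagents that add atoms: none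
Why: Claisen–Schmidt aldol condensation gives the thermodynamically favoured E-chalcone, placing ring A on the β-carbon and the 4-benzyloxyphenyl ring on the carbonyl, as needed for the flavan.

**Step 9**
Reactants: 11
Product: 12, 3-[4,6-bis(benzyloxy)-2-hydroxyphenyl]-1-[4-(benzyloxy)phenyl]propan-1-one
Conditions: [(Ph3P)CuH]6 (10 mol%), PhSiH3 (2 equiv), toluene, rt; then aq. NH4Cl
Reagents that add atoms: none (only hydride and proton are delivered)
Why: Cu–H conjugate reduction removes only the enone C=C and leaves the ketone and all benzyl ethers intact, where H2/Pd would debenzylate.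

**Step 10**
Reactants: 12
Product: 13, (1R)-3-[4,6-bis(benzyloxy)-2-hydroxyphenyl]-1-[4-(benzyloxy)phenyl]propan-1-ol
Conditions: RuCl[(R,R)-TsDPEN](p-cymene) (1 mol%), HCO2H/Et3N (5:2), CH2Cl2, 30 °C, 24 h
Reagents that add atoms: none (only hydrogen is added)
Why: Noyori asymmetric transfer hydrogenation of the aryl ketone with the (R,R)-catalyst gives the (R)-benzylic alcohol, which sets the future flavan C-2 after inversion.

**Step 11**
Reactants: 13
Product: 14, (2S)-5,7-bis(benzyloxy)-2-[4-(benzyloxy)phenyl]chromane
Conditions: PPh3, DIAD, THF, 0 °C → rt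
Reagents that add atoms: none (net loss of H2O)
Why: Intramolecular Mitsunobu O-alkylation by the ortho phenol closes the pyran ring with clean inversion at the carbinol carbon, so the (R)-alcohol becomes the (2S)-flavan.

**Step 12**
Reactants: 4; 15, chloroacetic acid
Product: 16, 1-[4,6-bis(benzyloxy)-2-hydroxyphenyl]-2-chloroethan-1-one
Conditions: BF3·OEt2, 75 °C, 2 h
Reagents that add atoms: none (15 is the numbered reactant)
Why: BF3-mediated ortho-acylation of the very electron-rich phenol proceeds through the chelated acyl-borate, as in the usual synthesis of 2-hydroxy-4,6-dialkoxyacetophenones.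

**Step 13**
Reactants: 16
Product: 17, 4,6-bis(benzyloxy)benzofuran-3(2H)-one
Conditions: NaOAc, EtOH, reflux
Reagents that add atoms: none (loss of HCl)
Why: The phenoxide displaces the primary α-chloride by 5-exo-tet O-alkylation, forming the coumaranone ring.

**Step 14**
Reactants: 17; 7
Product: 18, (Z)-4,6-bis(benzyloxy)-2-[4-(benzyloxy)benzylidene]benzofuran-3(2H)-one
Conditions: aq. NaOH, EtOH, rt
Reagents that add atoms: none (loss of H2O)
Why: Aldol condensation at C-2 of the coumaranone gives the thermodynamically preferred Z-aurone, with the aryl group cis to the ring oxygen.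

**Step 15**
Reactants: 18
Product: 19, rac-cis-aurone epoxide, O=C1c2c(OBn)cc(OBn)cc2O[C@@]14O[C@@H]4c4ccc(OBn)cc4 (one enantiomer drawn; aryl cis to O-1)
Conditions: DMDO (≈0.08 M in acetone), CH2Cl2, 0 °C, 1 h; concentrate cold and use at once
Reagents that add atoms: dimethyldioxirane, CC1(C)OO1
Why: Neutral, stereospecific syn-epoxidation of the enol-ether C=C retains the cis (aryl/O-1) relationship and avoids basic conditions that would open the epoxide.

**Step 16**
Reactants: 14 (1.0 equiv); 19 (2.0 equiv)
Product: 20, spiro-coupled carbinol (flavan C-8 bonded to C-2 of the benzofuranone, with CH(OH)Ar on the quaternary carbon)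
Conditions: Sc(OTf)3 (10 mol%), CH2Cl2, –40 → 0 °C; then prep-HPLC to separate diastereomers
Reagents that add atoms: none (epoxide O becomes the C-β OH; C8–H adds across the opened C–O bond)
Why: The Lewis acid opens the acetal-type C2–O bond of the epoxide (assisted by O-1), and the most nucleophilic and least hindered arene carbon C-8 (Friedel–Crafts) attacks from the face opposite the departing oxygen, so the epoxide configuration is transferred to the new quaternary centre; with racemic 19 and enantiopure 14 the two spiro epimers are diastereomers, and the natural one is isolated by HPLC.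

**Step 17**
Reactants: 20
Product: 21, deprotected polyphenol carbinol
Conditions: H2 (1 atm), Pd(OH)2/C, EtOAc/MeOH (1:1), rt, 16 h
Reagents that add atoms: none (only H atoms are added)
Why: Hydrogenolysis removes all six O-benzyl groups, which frees the 7-OH needed for ring closure, while the aryl ketone and the flavan and carbinol C–O bonds are expected to survive; no stereocentre is touched.

**Step 18**
Reactants: 21
Product: 22, Daphnodorin C
Conditions: p-TsOH·H2O (20 mol%), MeCN, 40 °C, 2 h
Reagents that add atoms: none (loss of H2O)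
Why: Acid ionises the 4-hydroxybenzylic alcohol to a p-quinone methide that the neighbouring 7-OH traps in a 5-exo oxa-cyclisation, forming the dihydrobenzofuran (oxa-Michael addition), and because ionisation is reversible the C-β centre settles in the favoured configuration with the aryl group cis to the ring oxygen O-1 and trans to the C-3 carbonyl, as in the target.

---

**Compound list**

| No. | Name | SMILES | Role |
|---|---|---|---|
| 1 | resorcinol | Oc1cccc(O)c1 | starting material |
| 2 | 1,3-bis(benzyloxy)benzene | c1ccc(COc2cccc(OCc3ccccc3)c2)cc1 | intermediate |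
| 3 | 3,5-bis(benzyloxy)phenyl-Bpin | CC1(C)OB(OC1(C)C)c1cc(OCc2ccccc2)cc(OCc2ccccc2)c1 | intermediate |
| 4 | 3,5-bis(benzyloxy)phenol | Oc1cc(OCc2ccccc2)cc(OCc2ccccc2)c1 | intermediate |
| 5 | 4-bromophenol | Oc1ccc(Br)cc1 | starting material |
| 6 | 1-(benzyloxy)-4-bromobenzene | Brc1ccc(OCc2ccccc2)cc1 | intermediate |
| 7 | 4-(benzyloxy)benzaldehyde | O=Cc1ccc(OCc2ccccc2)cc1 | intermediate |
| 8 | N-methoxy-N-methylacetamide | CON(C)C(C)=O | starting material |
| 9 | 4′-(benzyloxy)acetophenone | CC(=O)c1ccc(OCc2ccccc2)cc1 | intermediate |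
| 10 | 2-hydroxy-4,6-bis(benzyloxy)benzaldehyde | O=Cc1c(O)cc(OCc2ccccc2)cc1OCc1ccccc1 | intermediate |
| 11 | (E)-chalcone | O=C(/C=C/c1c(O)cc(OCc2ccccc2)cc1OCc1ccccc1)c1ccc(OCc2ccccc2)cc1 | intermediate |
| 12 | dihydrochalcone | O=C(CCc1c(O)cc(OCc2ccccc2)cc1OCc1ccccc1)c1ccc(OCc2ccccc2)cc1 | intermediate |
| 13 | (1R)-alcohol | O[C@H](CCc1c(O)cc(OCc2ccccc2)cc1OCc1ccccc1)c1ccc(OCc2ccccc2)cc1 | intermediate |
| 14 | (2S)-5,7,4′-tris(benzyloxy)flavan | c1ccc(cc1)COc1ccc(cc1)[C@@H]1CCc2c(OCc3ccccc3)cc(OCc3ccccc3)cc2O1 | intermediate (fragment A) |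
| 15 | chloroacetic acid | OC(=O)CCl | starting material |
| 16 | α-chloro-2-hydroxyacetophenone | O=C(CCl)c1c(O)cc(OCc2ccccc2)cc1OCc1ccccc1 | intermediate |
| 17 | 4,6-bis(benzyloxy)benzofuran-3(2H)-one | O=C1COc2cc(OCc3ccccc3)cc(OCc3ccccc3)c12 | intermediate |
| 18 | (Z)-tribenzyl aurone | O=C1c2c(OCc3ccccc3)cc(OCc3ccccc3)cc2O/C1=C\c1ccc(OCc2ccccc2)cc1 | intermediate |
| 19 | rac-aurone epoxide | O=C1c2c(OCc3ccccc3)cc(OCc3ccccc3)cc2O[C@@]14O[C@@H]4c4ccc(OCc5ccccc5)cc4 | intermediate (fragment B) |
| 20 | coupled hexabenzyl carbinol | O=C1c2c(OCc3ccccc3)cc(OCc3ccccc3)cc2O[C@@]1(c1c(OCc2ccccc2)cc(OCc2ccccc2)c3c1O[C@H](c1ccc(OCc2ccccc2)cc1)CC3)[C@H](O)c1ccc(OCc2ccccc2)cc1 | intermediate |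
| 21 | deprotected carbinol | O=C1c2c(O)cc(O)cc2O[C@@]1(c1c(O)cc(O)c3c1O[C@H](c1ccc(O)cc1)CC3)[C@H](O)c1ccc(O)cc1 | intermediate |
| 22 | Daphnodorin C | O=C1c2c(O)cc(O)cc2O[C@]12c1c(cc(O)c3c1O[C@H](c1ccc(O)cc1)CC3)O[C@H]2c1ccc(O)cc1 | target |

---

**Totals**
- Total steps: 18.
- Longest linear sequence: 11 steps (1 → 2 → 3 → 4 → 10 → 11 → 12 → 13 → 14 → 20 → 21 → 22, i.e. Steps 1, 2, 3, 7, 8, 9, 10, 11, 16, 17, 18).

**Three steps most likely to fail**
1. **Step 16 (epoxide Friedel–Crafts coupling).**
   - Risks: attack at benzylic C-β instead of C-2, C-6 instead of C-8 attack, ionisation of the flavan C2–O bond, and a near 1:1 mixture of spiro epimers.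
   - Fallback: change the bond-forming logic. Brominate 14 at C-8 (NBS), couple it by Pd-catalysed α-arylation with 2-(4-benzyloxybenzyl)-4,6-bis(benzyloxy)benzofuranone, and introduce the C-β oxygen afterwards by benzylic oxidation and cyclisation.
2. **Steps 10–11 (ATH then Mitsunobu).** The p-alkoxybenzylic cation can partly racemise the carbinol during Mitsunobu closure.
   - Fallback: use an asymmetric intramolecular oxa-Michael cyclisation of chalcone 11 (bifunctional thiourea or squaramide catalyst) to the (2S)-flavanone, then remove the C-4 carbonyl (NaBH4, then Et3SiH/TFA).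
3. **Step 17 (global hydrogenolysis).** The free benzylic carbinol or the flavan C2–O bond may be hydrogenolysed.
   - Fallback: mask the C-β oxygen as a methyl ether before debenzylation, and close the ring at the end by acid-mediated loss of MeOH through the same p-quinone methide.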